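**Strategy.** Ring C is disconnected at O1–C2 and C4–C4a. The key step exploits the A-ring phenol as a 1,3-bis-nucleophile (O1 and its ortho carbon C4a) and the C4–C3–C2 chain as a 1,3-bis-electrophile, whose benzylic C2 is activated by the 2'- and 4'-oxygen atoms of ring B. In one flask a C,O-dilithiated 3,4,5-trimethoxyphenol is acylated at C4a by an enantiopure Weinreb amide (C4), and acid then ionises the C2 hydroxyl so that O1 closes ring C trans to the C3 methoxy group. The precursor is the open-chain (2R,3S)-3-aryl-3-hydroxy-2-methoxypropanamide from an Evans glycolate aldol reaction; the benzyl ethers and the 5-methyl ether are cleaved last.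

Key step: step 7

Remark: compounds 1, 4, 5 and 10 are taken as commercial; the 5-hydroxyl is carried as a methyl ether because the two ortho positions of 10 are then equivalent.

**Step 1**
Reactants: 1 2-methoxybenzene-1,4-diol (methoxyhydroquinone)
Product: 2 1,4-bis(benzyloxy)-2-methoxybenzene
Conditions: BnBr (2.4 equiv), K2CO3 (3 equiv), DMF, 60 °C, N2
Reagents that add atoms: benzyl bromide, BrCc1ccccc1
Why: Williamson ether synthesis on both phenolic hydroxyls; the benzyl ethers should survive organolithium and Brønsted acid and fall to BCl3 at the end.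

**Step 2**
Reactants: 2 1,4-bis(benzyloxy)-2-methoxybenzene
Product: 3 2,5-bis(benzyloxy)-4-methoxybenzaldehyde
Conditions: POCl3 (1.5 equiv), DMF, 0 → 70 °C; then ice–water
Reagents that add atoms: N,N-dimethylformamide, CN(C)C=O; water, O
Why: Vilsmeier–Haack formylation should go to the ring position para to the methoxy group and ortho to a benzyloxy group, the same pattern by which 1,2,4-trialkoxybenzenes give 2,4,5-trialkoxybenzaldehydes.

**Step 3**
Reactants: 4 (R)-4-benzyloxazolidin-2-one; 5 methoxyacetyl chloride
Product: 6 (R)-4-benzyl-3-(2-methoxyacetyl)oxazolidin-2-one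
Conditions: n-BuLi (1.05 equiv), THF, −78 °C; then 5, −78 → 0 °C
Reagents that add atoms: none
Why: N-acylation of the lithiated oxazolidinone by the acid chloride, the standard loading of an Evans auxiliary.

**Step 4**
Reactants: 6 (R)-4-benzyl-3-(2-methoxyacetyl)oxazolidin-2-one; 3 2,5-bis(benzyloxy)-4-methoxybenzaldehyde
Product: 8 (R)-4-benzyl-3-[(2R,3S)-3-[2,5-bis(benzyloxy)-4-methoxyphenyl]-3-hydroxy-2-methoxypropanoyl]oxazolidin-2-one, via the dibutylboron (Z)-enolate 7 (not isolated)
Conditions: Bu2BOTf (1.2 equiv), i-Pr2NEt (1.4 equiv), CH2Cl2, −78 → 0 °C; 3, −78 → 0 °C; then pH 7 buffer, MeOH, 30% H2O2, 0 °C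
Reagents that add atoms: none
Why: Evans syn-aldol (glycolate) reaction: the Z(O)-boron enolate 7 reacts through a closed chair (Zimmerman–Traxler) transition state with the aldehyde on the face opposite the benzyl group, so the (R)-auxiliary should set both new centres as (2R,3S).

**Step 5**
Reactants: 8 the syn-aldol imide
Product: 9 (2R,3S)-3-[2,5-bis(benzyloxy)-4-methoxyphenyl]-3-hydroxy-N,2-dimethoxy-N-methylpropanamide
Conditions: MeNHOMe·HCl (3 equiv), AlMe3 (3 equiv), CH2Cl2, −20 → 0 °C; then aq. Rochelle salt
Reagents that add atoms: N,O-dimethylhydroxylamine hydrochloride, CNOC.Cl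
Why: Weinreb aminolysis of the imide by the aluminium amide, directed to the exocyclic carbonyl by the β-aluminium alkoxide; both stereocentres are untouched.

**Step 6**
Reactants: 10 3,4,5-trimethoxyphenol
Product: 11 2-bromo-3,4,5-trimethoxyphenol
Conditions: NBS (1.0 equiv), CH2Cl2, −78 → 0 °C
Reagents that add atoms: N-bromosuccinimide, O=C1CCC(=O)N1Br
Why: electrophilic aromatic bromination ortho to the hydroxyl; the two free positions are equivalent, so one equivalent of NBS at low temperature should give the monobromide.

**Step 7**
Reactants: 11 2-bromo-3,4,5-trimethoxyphenol; 9 the Weinreb amide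
Product: 16 (2R,3R)-2-[2,5-bis(benzyloxy)-4-methoxyphenyl]-3,5,6,7-tetramethoxychroman-4-one, via chloromagnesium alkoxide of the amide 12 (not isolated), via C,O-dilithiated phenol 13 (not isolated), via tetrahedral adduct 14 (not isolated), via open-chain hydroxy ketone 15 (not isolated)
Conditions: 11, n-BuLi (2.05 equiv), THF, −78 °C; 9, t-BuMgCl (1.0 equiv), THF, −78 °C; combine, −78 → −20 °C; then MsOH (6 equiv), −20 → 20 °C
Reagents that add atoms: none
Why: Bromine–lithium exchange on the lithium phenoxide of 11 gives the C,O-dianion 13, whose aryl carbon (the future C4a) adds to the Weinreb amide of 12 to give the chelated adduct 14, which can neither enolise nor take up a second aryl group. Methanesulfonic acid then releases the ketone 15 and ionises its benzylic hydroxyl, a step made easy by the 2'-benzyloxy and 4'-methoxy groups of ring B, and the carbonyl-chelated phenol oxygen O1 captures the cation. The closest known reaction types are the aryllithium–Weinreb amide ketone synthesis and the acid-catalysed cycloetherification used to close flavan and flavanone rings. Ring C closes by a 6-exo-trig capture of the quinone-methide-like benzylic cation (an SN1 etherification). The new centre C2 is controlled by the existing methoxy-bearing centre (C2 of 9, C3 of the product): with its C–H bond eclipsing the cation plane (allylic 1,3-strain), O1 should add anti to the methoxy group, and reversible ionisation of the O1–C2 bond should funnel any cis isomer to the diequatorial 2,3-trans product, so the carbinol configuration of 9 is not needed and the retained (R) centre fixes (2R,3R). The step needs C- over O-acylation at one defined ortho carbon, which the bromine position secures, and retention of the methoxy-bearing centre, which the non-enolisable adduct 14 secures in the basic stage and the fast ionisation of the electron-rich benzylic alcohol should secure in the acidic stage.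

**Step 8**
Reactants: 16 the protected flavanone
Product: 17 (2R,3R)-2-(2,5-dihydroxy-4-methoxyphenyl)-5-hydroxy-3,6,7-trimethoxychroman-4-one (target)
Conditions: BCl3 (6 equiv), pentamethylbenzene (6 equiv), CH2Cl2, −78 → 0 °C; then H2O
Reagents that add atoms: none
Why: Lewis-acid ether cleavage: BCl3 should remove both aryl benzyl ethers (benzyl cation trapped by pentamethylbenzene in a Friedel–Crafts reaction) and, through the six-membered chelate with the C4 carbonyl, only the peri 5-methyl ether, leaving the 6-, 7-, 4'- and aliphatic 3-methoxy groups and both stereocentres untouched.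

**Compound list**

1 | 2-methoxybenzene-1,4-diol (methoxyhydroquinone) | COc1cc(O)ccc1O | starting material
2 | 1,4-bis(benzyloxy)-2-methoxybenzene | COc1cc(OCc2ccccc2)ccc1OCc1ccccc1 | intermediate
3 | 2,5-bis(benzyloxy)-4-methoxybenzaldehyde | COc1cc(OCc2ccccc2)c(C=O)cc1OCc1ccccc1 | intermediate
4 | (R)-4-benzyloxazolidin-2-one | O=C1N[C@H](Cc2ccccc2)CO1 | starting material
5 | methoxyacetyl chloride | COCC(=O)Cl | starting material
6 | (R)-4-benzyl-3-(2-methoxyacetyl)oxazolidin-2-one | COCC(=O)N1[C@H](Cc2ccccc2)COC1=O | intermediate
7 | dibutylboron (Z)-enolate of 6 | CO/C=C(\OB(CCCC)CCCC)N1[C@H](Cc2ccccc2)COC1=O | intermediate (not isolated)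
8 | (R)-4-benzyl-3-[(2R,3S)-3-[2,5-bis(benzyloxy)-4-methoxyphenyl]-3-hydroxy-2-methoxypropanoyl]oxazolidin-2-one | O=C1OC[C@@H](Cc2ccccc2)N1C(=O)[C@H](OC)[C@@H](O)c1cc(OCc2ccccc2)c(OC)cc1OCc1ccccc1 | intermediate
9 | (2R,3S)-3-[2,5-bis(benzyloxy)-4-methoxyphenyl]-3-hydroxy-N,2-dimethoxy-N-methylpropanamide | CON(C)C(=O)[C@H](OC)[C@@H](O)c1cc(OCc2ccccc2)c(OC)cc1OCc1ccccc1 | intermediate
10 | 3,4,5-trimethoxyphenol | COc1cc(O)cc(OC)c1OC | starting material
11 | 2-bromo-3,4,5-trimethoxyphenol | COc1cc(O)c(Br)c(OC)c1OC | intermediate
12 | chloromagnesium alkoxide of 9 | CON(C)C(=O)[C@H](OC)[C@@H](O[Mg]Cl)c1cc(OCc2ccccc2)c(OC)cc1OCc1ccccc1 | intermediate (not isolated)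
13 | lithium 2-lithio-3,4,5-trimethoxyphenoxide | COc1cc(O[Li])c([Li])c(OC)c1OC | intermediate (not isolated)
14 | tetrahedral N-methoxy-N-methyl hemiaminal adduct (Li/Mg alkoxides) | CON(C)C(O[Li])(c1c(O[Li])cc(OC)c(OC)c1OC)[C@H](OC)[C@@H](O[Mg]Cl)c1cc(OCc2ccccc2)c(OC)cc1OCc1ccccc1 | intermediate (not isolated)
15 | (2R,3S)-3-[2,5-bis(benzyloxy)-4-methoxyphenyl]-3-hydroxy-1-(2-hydroxy-4,5,6-trimethoxyphenyl)-2-methoxypropan-1-one | COc1cc(O)c(C(=O)[C@H](OC)[C@@H](O)c2cc(OCc3ccccc3)c(OC)cc2OCc2ccccc2)c(OC)c1OC | intermediate (not isolated)
16 | (2R,3R)-2-[2,5-bis(benzyloxy)-4-methoxyphenyl]-3,5,6,7-tetramethoxychroman-4-one | COc1cc(OCc4ccccc4)c([C@H]2Oc3cc(OC)c(OC)c(OC)c3C(=O)[C@@H]2OC)cc1OCc1ccccc1 | intermediate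
17 | (2R,3R)-2-(2,5-dihydroxy-4-methoxyphenyl)-5-hydroxy-3,6,7-trimethoxychroman-4-one | COc1cc(O)c([C@H]2Oc3cc(OC)c(OC)c(O)c3C(=O)[C@@H]2OC)cc1O | target

**Step count and risks**

Total steps: 8. Longest linear sequence: 6 steps (1, 2, 4, 5, 7, 8).

Steps most likely to fail:

1. Step 7. In the acidic stage, loss of water across C2–C3 of the released ketone to an achiral enone could compete with ring closure; the enone would re-close without control and erode enantiopurity. The benzylic cation could also be captured by another arene. Fallback: set out from 9 and 11, run the same addition, but quench the adduct with aqueous NH4Cl at −78 °C and isolate the hydroxy ketone 15. Then close the ring by an intramolecular Mitsunobu etherification (PPh3, DIAD, THF, 0 °C). This displaces the benzylic hydroxyl with inversion under neutral conditions, so the syn (2R,3S) arrangement should give the 2,3-trans (2R,3R) product, and the route is rejoined at 16. This fallback makes no compound beyond the list (F0).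

2. Step 8. Over-cleavage may occur: the 6-methyl ether next to the newly formed 5-O–boron group, or the 3-methyl ether through its five-membered chelate with the carbonyl. Lewis-acid opening of the O1–C2 bond with epimerisation is also possible. Fallback: set out from 16 and split the deprotection into two orthogonal operations. Hydrogenolysis (H2, Pd/C, EtOAc, short reaction time) should give (2R,3R)-2-(2,5-dihydroxy-4-methoxyphenyl)-3,5,6,7-tetramethoxychroman-4-one F1. Chelation-controlled demethylation of the 5-methyl ether alone with AlCl3 (2 equiv) in MeCN at 0 °C → room temperature then returns to 17.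

3. Step 5. The aluminium aldolate of this electron-rich benzylic carbinol may undergo retro-aldol cleavage, or the amide may attack the ring carbonyl of the auxiliary. Fallback: set out from 8 and remove the auxiliary by hydrolysis with LiOH/H2O2 in THF–H2O at 0 °C to give (2R,3S)-3-[2,5-bis(benzyloxy)-4-methoxyphenyl]-3-hydroxy-2-methoxypropanoic acid F2. Couple F2 with MeNHOMe·HCl (EDC·HCl, HOBt, N-methylmorpholine, CH2Cl2) to return to 9.

**Further compounds**

F0 | step 7 | none | none
F1 | step 8 | (2R,3R)-2-(2,5-dihydroxy-4-methoxyphenyl)-3,5,6,7-tetramethoxychroman-4-one | COc1cc(O)c([C@H]2Oc3cc(OC)c(OC)c(OC)c3C(=O)[C@@H]2OC)cc1O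
F2 | step 5 | (2R,3S)-3-[2,5-bis(benzyloxy)-4-methoxyphenyl]-3-hydroxy-2-methoxypropanoic acid | OC(=O)[C@H](OC)[C@@H](O)c1cc(OCc2ccccc2)c(OC)cc1OCc1ccccc1
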